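**Assumptions**
- The target has no stereocentre or stereoaxis, so it is achiral and "single enantiomer" does not apply. The only stereo-elements in the route are an E-alkene and one racemic sp3 carbon, and both are erased by step 6.
- Sulfate monoesters are drawn in the acid form, as in the target SMILES. In practice they are handled as Bu4N+ or K+ salts, and counter-ions are not counted as added atoms.

## Retrosynthetic overview
1. The route avoids the usual plan (chalcone/Algar–Flynn–Oyamada (AFO) flavonol synthesis, a 3'-protected rhamnetin, then triple sulfation). Instead the 5- and 4'-sulfates go on the fragments first and act as their own protecting groups, because aryl sulfate anions are inert to base, nucleophiles and peroxide. Every step that carries a sulfate is neutral or basic, and no protecting groups are used.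
2. The last bond made is 3-O–S, by acidity-controlled carbodiimide sulfation of rhamnetin 5,4'-disulfate. The 3'-OH, which sits ortho to a sulfate, is left free.
3. The flavonol C-ring comes from a 2-aryl-3-nitro-2H-chromene, with NO2 as a latent 3-oxygen. Alkaline H2O2 converts C3–NO2/C4–H into C3–OH/C4=O. The six-membered ring already exists, so no aurone can form.
4. The nitrochromene comes from a one-pot oxa-Michael/Henry union (O1–C2 and C3–C4 bonds). The partners are monosulfated 2,6-dihydroxy-4-methoxybenzaldehyde and 4-O-sulfated 3,4-dihydroxy-β-nitrostyrene.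
5. Ring order: rings A and B are purchased (phloroglucinaldehyde and protocatechualdehyde; C3 comes from nitromethane). Ring C is the only ring formed (step 5) and is aromatised in step 6.

## Route

**Step 1**
Reactants: 1, 2,4,6-trihydroxybenzaldehyde
Product: 2, 2,6-dihydroxy-4-methoxybenzaldehyde
Conditions: Me2SO4 (1.0 equiv), K2CO3 (1.0 equiv), acetone, 0 °C → rt
Reagents that add atoms: dimethyl sulfate, COS(=O)(=O)OC (CH3 retained)
Why: Williamson O-methylation is site-selective because the 4-OH is the most acidic hydroxyl and the only one not engaged with the formyl group, and the over-methylated by-product is removed by chromatography.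

**Step 2**
Reactants: 2, 2,6-dihydroxy-4-methoxybenzaldehyde
Product: 3, 2-formyl-3-hydroxy-5-methoxyphenyl hydrogen sulfate (Bu4N+ salt)
Conditions: Bu4NHSO4 (1.1 equiv), DCC (3 equiv), pyridine, 4 °C, 16 h; filter off dicyclohexylurea (DCU)
Reagents that add atoms: tetrabutylammonium hydrogen sulfate, CCCC[N+](CCCC)(CCCC)CCCC.OS(=O)(=O)[O-] (SO3 retained)
Why: Carbodiimide-mediated sulfation desymmetrises 2, since only one of the two equivalent OH groups can chelate the C=O at a time and the free one reacts, after which the remaining OH is locked in the chelate like a flavonoid 5-OH, which this mild reagent does not sulfate.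

**Step 3**
Reactants: 4, 3,4-dihydroxybenzaldehyde; 5, nitromethane
Product: 6, (E)-4-(2-nitroethenyl)benzene-1,2-diol
Conditions: MeNO2 (5 equiv), NH4OAc, AcOH, 100 °C, 2 h
Reagents that add atoms: nitromethane (5), C[N+](=O)[O-]
Why: The Henry (nitroaldol) condensation–dehydration tolerates a free catechol and gives the thermodynamic E-nitroalkene, and it is run before sulfation so that no sulfate is exposed to hot acid.

**Step 4**
Reactants: 6, (E)-4-(2-nitroethenyl)benzene-1,2-diol
Product: 7, 2-hydroxy-4-[(E)-2-nitroethenyl]phenyl hydrogen sulfate (Bu4N+ salt)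
Conditions: Bu4NHSO4 (1.05 equiv), DCC (3 equiv), pyridine, 4 °C, 6–12 h
Reagents that add atoms: tetrabutylammonium hydrogen sulfate, CCCC[N+](CCCC)(CCCC)CCCC.OS(=O)(=O)[O-] (SO3 retained)
Why: Carbodiimide-mediated sulfation follows acidity, so the OH para to the nitrovinyl group (pKa about 7) reacts first and the OH ortho to the new sulfate is not touched, matching the 4'-over-3' preference this reagent shows on flavonoid catechols (regiochemistry confirmed by HMBC and 13C sulfation shifts).

**Step 5 (key union, ring C formed)**
Reactants: 3, 2-formyl-3-hydroxy-5-methoxyphenyl hydrogen sulfate; 7, 2-hydroxy-4-[(E)-2-nitroethenyl]phenyl hydrogen sulfate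
Product: 8, (±)-2-[3-hydroxy-4-(sulfooxy)phenyl]-7-methoxy-3-nitro-2H-chromen-5-yl hydrogen sulfate (bis-Bu4N+ salt)
Conditions: DABCO (0.5 equiv), MeCN, 4 Å MS, 45 °C, 24–48 h
Reagents that add atoms: none (H2O is lost)
Why: In this tandem oxa-Michael/intramolecular Henry/dehydration, the phenoxide of 3 adds to the aryl-bearing carbon of 7 and the nitronate closes irreversibly on the adjacent CHO, while the 4'-sulfate prevents a deactivating para-phenoxide, the sulfate anions ignore amine base, and the new C2 centre forms racemic and is destroyed in step 6.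

**Step 6 (nitro → oxygen swap, ring C aromatised)**
Reactants: 8, the 3-nitro-2H-chromene disulfate
Product: 9, rhamnetin 5,4'-di-O-sulfate = 3-hydroxy-2-[3-hydroxy-4-(sulfooxy)phenyl]-7-methoxy-4-oxo-4H-chromen-5-yl hydrogen sulfate
Conditions: 30% H2O2 (5 equiv), 2 M NaOH (4 equiv), MeOH–H2O, 0 °C → rt, 3 h; Na2SO3 quench, adjust to pH 7, C18 chromatography
Reagents that add atoms: hydrogen peroxide, OO (gives the 3-O and 4-O; the 4-O may instead come from hydroxide/water, O)
Why: Weitz–Scheffer nucleophilic epoxidation of the nitroalkene is followed by HOO−/HO− opening at C4 with loss of nitrite (giving C3=O) and Kornblum–DeLaMare or AFO-type oxidation to the chroman-3,4-dione, which enolises to the flavonol; this conversion is known for simple 2-aryl-3-nitrochromenes, aurone formation is impossible here, and aryl sulfate anions are inert to alkaline peroxide.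

**Step 7**
Reactants: 9, rhamnetin 5,4'-di-O-sulfate
Product: 10, rhamnetin 3,5,4'-tri-O-sulfate (target)
Conditions: Bu4NHSO4 (3 equiv), DCC (10 equiv), pyridine, 4 °C → rt, 48–72 h; filter off DCU; KOAc/MeOH to precipitate the K3 salt; strong-acid cation-exchange resin (H+ form), H2O, 0 °C, lyophilise to obtain the acid form
Reagents that add atoms: tetrabutylammonium hydrogen sulfate, CCCC[N+](CCCC)(CCCC)CCCC.OS(=O)(=O)[O-] (SO3 retained)
Why: Carbodiimide-mediated sulfation takes the acidic enolic 3-OH but does not sulfate a phenol flanked by an ortho sulfate, so of the two remaining hydroxyls only O-3 reacts and the 3'-OH stays free.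

## Compound list
1 | 2,4,6-trihydroxybenzaldehyde | O=Cc1c(O)cc(O)cc1O | starting material
2 | 2,6-dihydroxy-4-methoxybenzaldehyde | COc1cc(O)c(C=O)c(O)c1 | intermediate
3 | 2-formyl-3-hydroxy-5-methoxyphenyl hydrogen sulfate | COc1cc(O)c(C=O)c(OS(=O)(=O)O)c1 | intermediate
4 | 3,4-dihydroxybenzaldehyde | O=Cc1ccc(O)c(O)c1 | starting material
5 | nitromethane | C[N+](=O)[O-] | starting material
6 | (E)-4-(2-nitroethenyl)benzene-1,2-diol | O=[N+]([O-])/C=C/c1ccc(O)c(O)c1 | intermediate
7 | 2-hydroxy-4-[(E)-2-nitroethenyl]phenyl hydrogen sulfate | O=[N+]([O-])/C=C/c1ccc(OS(=O)(=O)O)c(O)c1 | intermediate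
8 | (±)-2-[3-hydroxy-4-(sulfooxy)phenyl]-7-methoxy-3-nitro-2H-chromen-5-yl hydrogen sulfate (racemic at C2) | COc1cc(OS(=O)(=O)O)c2C=C([N+](=O)[O-])C(c3ccc(OS(=O)(=O)O)c(O)c3)Oc2c1 | intermediate
9 | rhamnetin 5,4'-di-O-sulfate | COc1cc(OS(=O)(=O)O)c2c(=O)c(O)c(-c3ccc(OS(=O)(=O)O)c(O)c3)oc2c1 | intermediate
10 | rhamnetin 3,5,4'-tri-O-sulfate (achiral) | COc1cc(OS(=O)(=O)O)c2c(=O)c(OS(=O)(=O)O)c(-c3ccc(OS(=O)(=O)O)c(O)c3)oc2c1 | target

## Summary
Total steps: 7. Longest linear sequence: 5 (steps 1→2→5→6→7, or equally 3→4→5→6→7). No protecting groups are used.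

**Steps most likely to fail**
1. **Step 5.** Both partners are anionic, and the aldehyde is electron-rich and 2,6-disubstituted.
   - Fallback: change the C-ring disconnection to the acetophenone series.
   - Monosulfate commercial 2',6'-dihydroxy-4'-methoxyacetophenone, then run a Claisen–Schmidt condensation with 4-formyl-2-hydroxyphenyl sulfate in aqueous KOH.
   - Close to the flavanone and oxidise its enolate (O2/KOtBu or PhI(OAc)2/KOH) to 9. This keeps the sulfate-first, all-basic logic.
2. **Step 6.** The peri 5-sulfate shields C4 and repels HOO−, and the flavonol may over-oxidise.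
   - Fallback: replace oxidative denitration with a reductive/Nef sequence.
   - Reduce 8 by NaBH4 1,4-reduction to the 3-nitrochroman, then carry out a basic oxidative Nef reaction on the nitronate to give the flavan-3-one.
   - Base/O2 autoxidation at the doubly activated C4 then gives the 3,4-dione, which is flavonol 9.
3. **Step 7.** Selectivity for 3-OH over 3'-OH may be poor, or the dianionic substrate may react slowly.
   - Fallback: give up the protecting-group-free endgame and run steps 3–6 from 3-(benzyloxy)-4-hydroxybenzaldehyde.
   - Sulfate the only free OH (O-3) exhaustively with SO3·NMe3.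
   - Remove the benzyl group by neutral hydrogenolysis (H2, Pd/C) on the salt.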